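**Retrosynthetic overview**
1. The target comes from its N-(4-methoxybenzyl), 8-O-TBS derivative by a single acidolysis (N–CH2Ar and O–Si).
2. Key disconnection C5–C6 (with C1'–H). The strategy rests on C5, an H-bearing stereocentre bonded to C4a of the 4-pyridone ring, to the ring methylene C6 and to the unfunctionalised chain carbon C1'. This is the pattern left by hydrocupration of a C5=C1' alkenyl pyridone followed by alkylation with a C6 bromide, which closes the carbocycle C4a–C5–C6–C7–C8–C8a.
3. The bromo alkene precursor comes from a 5-iodo-4-pyridone and an (E)-alkenylboronate (Suzuki coupling, C4a–C5), then primary OH → Br.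
4. The pyridone ring comes from a 1,3,5-triketone and 4-methoxybenzylamine. The triketone comes from the dianion of 3-methoxypentane-2,4-dione and a Weinreb amide made from (R)-α-hydroxy-γ-butyrolactone, which supplies C8 (R), C7 and C6.
5. Ring order: pyridone ring first (step 4), carbocycle second (step 10).

Key step: step 10

Atom labels (N1, C2 … C8a; C1' = first chain carbon on C5) follow the tetrahydroquinolinone numbering of the target and are also used for acyclic precursors.
The DTBM-SEGPHOS enantiomer that places copper on the Re face of C5 of the alkenyl 4-pyridone is chosen by trial.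

**Route**

Step 1
Reactants: 1 (R)-α-hydroxy-γ-butyrolactone
Product: 2 (2R)-2,4-dihydroxy-N-methoxy-N-methylbutanamide
Conditions: MeNH(OMe)·HCl, AlMe3, CH2Cl2, 0 °C → rt; aqueous potassium sodium tartrate work-up; used without storage
Reagents that add atoms: N,O-dimethylhydroxylamine hydrochloride, CNOC.Cl
Why: Weinreb aminolysis of the lactone by the aluminium amide opens the ring at the acyl C–O bond without touching the α-stereocentre and frees the primary hydroxyl that later becomes the C6 leaving group.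

Step 2
Reactants: 2 (2R)-2,4-dihydroxy-N-methoxy-N-methylbutanamide
Product: 3 (2R)-2,4-bis[(tert-butyldimethylsilyl)oxy]-N-methoxy-N-methylbutanamide
Conditions: TBSCl, imidazole, DMF, rt
Reagents that add atoms: tert-butyldimethylsilyl chloride, CC(C)(C)[Si](C)(C)Cl
Why: Standard silylation of both hydroxyls stops relactonisation and gives a primary and a hindered secondary silyl ether that can be told apart later.

Step 3
Reactants: 4 3-methoxypentane-2,4-dione; 3 (2R)-2,4-bis[(tert-butyldimethylsilyl)oxy]-N-methoxy-N-methylbutanamide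
Product: 6 (7R)-7,9-bis[(tert-butyldimethylsilyl)oxy]-3-methoxynonane-2,4,6-trione (keto–enol mixture, C3 not defined), via dilithium dienediolate 5 (not isolated)
Conditions: 4 (1.5 equiv), LiN(iPr)2 (3.1 equiv), THF, −78 → 0 °C; then 3, −78 → −20 °C; AcOH quench
Reagents that add atoms: none
Why: The terminal carbanion of the β-diketone dianion acylates the Weinreb amide (Claisen-type dianion acylation) through a chelated tetrahedral adduct that releases the 1,3,5-triketone only on quench, so over-addition is avoided and the α-silyloxy centre is not enolised.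

Step 4
Reactants: 6 (7R)-7,9-bis[(tert-butyldimethylsilyl)oxy]-3-methoxynonane-2,4,6-trione; 7 4-methoxybenzylamine
Product: 9 6-[(1R)-1,3-bis[(tert-butyldimethylsilyl)oxy]propyl]-3-methoxy-1-(4-methoxybenzyl)-2-methylpyridin-4(1H)-one, via enaminone 8 (not isolated)
Conditions: 7 (1.5 equiv), AcOH (1 equiv), 4 Å MS, toluene, 70 °C
Reagents that add atoms: none
Why: Condensation of the primary amine with the triketone gives the chelated enaminone, whose nitrogen adds to the ketone carbon that becomes C8a and loses water to give the aromatic 4-pyridone (triketone–amine pyridone synthesis), under buffered conditions chosen to keep C8 from enolising.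

Step 5
Reactants: 9 6-[(1R)-1,3-bis[(tert-butyldimethylsilyl)oxy]propyl]-3-methoxy-1-(4-methoxybenzyl)-2-methylpyridin-4(1H)-one
Product: 10 6-[(1R)-1,3-bis[(tert-butyldimethylsilyl)oxy]propyl]-5-iodo-3-methoxy-1-(4-methoxybenzyl)-2-methylpyridin-4(1H)-one
Conditions: NIS, MeCN, rt
Reagents that add atoms: N-iodosuccinimide, O=C1CCC(=O)N1I
Why: Electrophilic iodination takes place at the only free ring carbon, the nucleophilic α-carbon of the vinylogous amide (C4a), as is usual for 4-pyridones.

Step 6
Reactants: 11 6-phenylhex-1-yne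
Product: 12 4,4,5,5-tetramethyl-2-[(E)-6-phenylhex-1-en-1-yl]-1,3,2-dioxaborolane
Conditions: HBpin, Cp2Zr(H)Cl (5 mol%), Et3N (10 mol%), neat, 60 °C
Reagents that add atoms: pinacolborane, CC1(C)OBOC1(C)C
Why: Zirconocene hydride-catalysed syn-hydroboration of the terminal alkyne places boron on the terminal carbon and gives the (E)-alkenylboronate.

Step 7
Reactants: 10 6-[(1R)-1,3-bis[(tert-butyldimethylsilyl)oxy]propyl]-5-iodo-3-methoxy-1-(4-methoxybenzyl)-2-methylpyridin-4(1H)-one; 12 4,4,5,5-tetramethyl-2-[(E)-6-phenylhex-1-en-1-yl]-1,3,2-dioxaborolane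
Product: 13 6-[(1R)-1,3-bis[(tert-butyldimethylsilyl)oxy]propyl]-3-methoxy-1-(4-methoxybenzyl)-2-methyl-5-[(E)-6-phenylhex-1-en-1-yl]pyridin-4(1H)-one
Conditions: Pd(OAc)2 (5 mol%), SPhos (10 mol%), K3PO4, THF/H2O, 60 °C
Reagents that add atoms: none
Why: Suzuki–Miyaura coupling of the 3-iodo-4-pyridone with the alkenylboronate forms the C4a–C5 bond with retention of the (E) geometry, the bulky biarylphosphine coping with the two flanking substituents.

Step 8
Reactants: 13 6-[(1R)-1,3-bis[(tert-butyldimethylsilyl)oxy]propyl]-3-methoxy-1-(4-methoxybenzyl)-2-methyl-5-[(E)-6-phenylhex-1-en-1-yl]pyridin-4(1H)-one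
Product: 14 6-[(1R)-1-[(tert-butyldimethylsilyl)oxy]-3-hydroxypropyl]-3-methoxy-1-(4-methoxybenzyl)-2-methyl-5-[(E)-6-phenylhex-1-en-1-yl]pyridin-4(1H)-one
Conditions: HF·pyridine, pyridine, THF, 0 °C
Reagents that add atoms: none
Why: Buffered fluoride cleaves the unhindered primary silyl ether much faster than the secondary one wedged between the ring and the N-benzyl group (selective desilylation).

Step 9
Reactants: 14 6-[(1R)-1-[(tert-butyldimethylsilyl)oxy]-3-hydroxypropyl]-3-methoxy-1-(4-methoxybenzyl)-2-methyl-5-[(E)-6-phenylhex-1-en-1-yl]pyridin-4(1H)-one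
Product: 15 6-[(1R)-3-bromo-1-[(tert-butyldimethylsilyl)oxy]propyl]-3-methoxy-1-(4-methoxybenzyl)-2-methyl-5-[(E)-6-phenylhex-1-en-1-yl]pyridin-4(1H)-one
Conditions: CBr4, PPh3, imidazole, CH2Cl2, 0 °C; used at once
Reagents that add atoms: carbon tetrabromide, BrC(Br)(Br)Br
Why: Appel bromination converts the primary alcohol into the bromide under neutral conditions that leave the silyl ether, the alkene and the N-alkyl pyridone untouched.

Step 10
Reactants: 15 6-[(1R)-3-bromo-1-[(tert-butyldimethylsilyl)oxy]propyl]-3-methoxy-1-(4-methoxybenzyl)-2-methyl-5-[(E)-6-phenylhex-1-en-1-yl]pyridin-4(1H)-one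
Product: 16 (5S,8R)-8-[(tert-butyldimethylsilyl)oxy]-3-methoxy-1-(4-methoxybenzyl)-2-methyl-5-(5-phenylpentyl)-5,6,7,8-tetrahydroquinolin-4(1H)-one
Conditions: Cu(OAc)2 (5 mol%), DTBM-SEGPHOS (5.5 mol%, as whichever enantiomer delivers the 5S configuration), (MeO)2MeSiH (3 equiv), LiOMe (2 equiv), THF, rt → 40 °C
Reagents that add atoms: none
Why: Cu(OAc)2, the bisphosphine and the silane give a monovalent copper hydride that adds syn across the C5=C1' alkene with hydrogen on C1' and copper on C5, where the organocopper is stabilised by the pyridone π system like a benzylic copper; the C5–Cu carbon then displaces the tethered primary C6 bromide with retention at C5, and LiOMe with the silane turns the copper bromide back into the hydride. The closest known reaction type is the copper hydride-catalysed enantioselective intramolecular hydroalkylation of β-substituted alkenyl arenes carrying an alkyl bromide, here applied to an alkenyl 4-pyridone. The carbocycle (C4a, C5, C6, C7, C8, C8a) closes in a 6-exo-tet mode. C5 is set by the ligand, which has to deliver copper to the Re face of C5 to give 5S, that is, the side chain cis to the C8 silyloxy group; the 8R centre is untouched, and any 8S material would leave here as the separable trans diastereomer. The step needs copper on C5 and not C1' (favoured by conjugation with the ring and by six- over seven-membered closure), hydrocupration faster than direct reduction of the bromide (a primary bromide is reduced only slowly by the bulky hydride), and no quaternisation at nitrogen, which the N-benzyl group secures.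

Step 11
Reactants: 16 (5S,8R)-8-[(tert-butyldimethylsilyl)oxy]-3-methoxy-1-(4-methoxybenzyl)-2-methyl-5-(5-phenylpentyl)-5,6,7,8-tetrahydroquinolin-4(1H)-one
Product: 18 (5S,8R)-8-hydroxy-3-methoxy-2-methyl-5-(5-phenylpentyl)-5,6,7,8-tetrahydroquinolin-4(1H)-one, via N-PMB alcohol 17 (not isolated)
Conditions: TFA/H2O (19:1), anisole, rt then 70 °C; NaHCO3 work-up
Reagents that add atoms: none
Why: Aqueous acid first hydrolyses the silyl ether and then, on heating, ionises the N–CH2Ar bond of the O-protonated pyridone (acidolysis of the N-4-methoxybenzyl group, cation trapped by anisole), while the C8 hydroxyl next to the electron-poor C8a of the protonated ring does not ionise and C5 has no leaving group, so both stereocentres are kept.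

**Compound list**
1 | (R)-α-hydroxy-γ-butyrolactone [(3R)-3-hydroxyoxolan-2-one] | O=C1OCC[C@H]1O | starting material
2 | (2R)-2,4-dihydroxy-N-methoxy-N-methylbutanamide | CON(C)C(=O)[C@H](O)CCO | intermediate
3 | (2R)-2,4-bis[(tert-butyldimethylsilyl)oxy]-N-methoxy-N-methylbutanamide | CON(C)C(=O)[C@H](O[Si](C)(C)C(C)(C)C)CCO[Si](C)(C)C(C)(C)C | intermediate
4 | 3-methoxypentane-2,4-dione | CC(=O)C(OC)C(C)=O | starting material
5 | dilithium 3-methoxypenta-1,3-diene-2,4-diolate (dianion of 4) | [Li+].[Li+].C=C([O-])C(OC)=C(C)[O-] | intermediate (not isolated)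
6 | (7R)-7,9-bis[(tert-butyldimethylsilyl)oxy]-3-methoxynonane-2,4,6-trione | CC(=O)C(OC)C(=O)CC(=O)[C@H](O[Si](C)(C)C(C)(C)C)CCO[Si](C)(C)C(C)(C)C | intermediate
7 | 4-methoxybenzylamine | NCc1ccc(OC)cc1 | starting material
8 | (2E,7R)-7,9-bis[(tert-butyldimethylsilyl)oxy]-3-methoxy-2-[(4-methoxybenzyl)amino]non-2-ene-4,6-dione (N–H···O=C chelated enaminone) | COc1ccc(CN/C(C)=C(OC)\C(=O)CC(=O)[C@H](O[Si](C)(C)C(C)(C)C)CCO[Si](C)(C)C(C)(C)C)cc1 | intermediate (not isolated)
9 | 6-[(1R)-1,3-bis[(tert-butyldimethylsilyl)oxy]propyl]-3-methoxy-1-(4-methoxybenzyl)-2-methylpyridin-4(1H)-one | COc1c(C)n(Cc2ccc(OC)cc2)c([C@H](O[Si](C)(C)C(C)(C)C)CCO[Si](C)(C)C(C)(C)C)cc1=O | intermediate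
10 | 6-[(1R)-1,3-bis[(tert-butyldimethylsilyl)oxy]propyl]-5-iodo-3-methoxy-1-(4-methoxybenzyl)-2-methylpyridin-4(1H)-one | COc1c(C)n(Cc2ccc(OC)cc2)c([C@H](O[Si](C)(C)C(C)(C)C)CCO[Si](C)(C)C(C)(C)C)c(I)c1=O | intermediate
11 | 6-phenylhex-1-yne | C#CCCCCc1ccccc1 | starting material
12 | 4,4,5,5-tetramethyl-2-[(E)-6-phenylhex-1-en-1-yl]-1,3,2-dioxaborolane | CC1(C)OB(/C=C/CCCCc2ccccc2)OC1(C)C | intermediate
13 | 6-[(1R)-1,3-bis[(tert-butyldimethylsilyl)oxy]propyl]-3-methoxy-1-(4-methoxybenzyl)-2-methyl-5-[(E)-6-phenylhex-1-en-1-yl]pyridin-4(1H)-one | COc1c(C)n(Cc2ccc(OC)cc2)c([C@H](O[Si](C)(C)C(C)(C)C)CCO[Si](C)(C)C(C)(C)C)c(/C=C/CCCCc2ccccc2)c1=O | intermediate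
14 | 6-[(1R)-1-[(tert-butyldimethylsilyl)oxy]-3-hydroxypropyl]-3-methoxy-1-(4-methoxybenzyl)-2-methyl-5-[(E)-6-phenylhex-1-en-1-yl]pyridin-4(1H)-one | COc1c(C)n(Cc2ccc(OC)cc2)c([C@H](O[Si](C)(C)C(C)(C)C)CCO)c(/C=C/CCCCc2ccccc2)c1=O | intermediate
15 | 6-[(1R)-3-bromo-1-[(tert-butyldimethylsilyl)oxy]propyl]-3-methoxy-1-(4-methoxybenzyl)-2-methyl-5-[(E)-6-phenylhex-1-en-1-yl]pyridin-4(1H)-one | COc1c(C)n(Cc2ccc(OC)cc2)c([C@H](O[Si](C)(C)C(C)(C)C)CCBr)c(/C=C/CCCCc2ccccc2)c1=O | intermediate (key-step precursor)
16 | (5S,8R)-8-[(tert-butyldimethylsilyl)oxy]-3-methoxy-1-(4-methoxybenzyl)-2-methyl-5-(5-phenylpentyl)-5,6,7,8-tetrahydroquinolin-4(1H)-one | COc1c(C)n(Cc3ccc(OC)cc3)c2c(c1=O)[C@@H](CCCCCc1ccccc1)CC[C@H]2O[Si](C)(C)C(C)(C)C | intermediate (key-step product)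
17 | (5S,8R)-8-hydroxy-3-methoxy-1-(4-methoxybenzyl)-2-methyl-5-(5-phenylpentyl)-5,6,7,8-tetrahydroquinolin-4(1H)-one | COc1c(C)n(Cc3ccc(OC)cc3)c2c(c1=O)[C@@H](CCCCCc1ccccc1)CC[C@H]2O | intermediate (not isolated)
18 | (5S,8R)-8-hydroxy-3-methoxy-2-methyl-5-(5-phenylpentyl)-5,6,7,8-tetrahydroquinolin-4(1H)-one | COc1c(C)[nH]c2c(c1=O)[C@@H](CCCCCc1ccccc1)CC[C@H]2O | target

**Step count**
Total steps: 11. Longest linear sequence: 10 (steps 1–5 and 7–11; step 6 is the side branch).

**Steps most likely to fail**

1. Step 10. Hydrocupration of the electron-rich alkenyl pyridone, which is flanked on both sides, may be slow, so that reduction of the C–Br bond or plain reduction of the alkene overtakes cyclisation; the ligand may also give poor facial selectivity against the resident C8 centre.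
Fallback, setting out from iodide 10 and alkyne 11 and coming back at 16: the primary silyl ether of 10 is cleaved (HF·pyridine, pyridine, THF, 0 °C) to the iodo alcohol F1, and Appel bromination (CBr4, PPh3) gives the iodo bromide F2. The lithium acetylide of 11 (n-BuLi, THF/DMPU, −78 °C → rt) displaces the bromide and gives the internal alkyne F3. A reductive Heck cyclisation (Pd(OAc)2, PPh3, HCO2Na, DMF, 80 °C) then closes the carbocycle through the C4a–C5 bond: zerovalent palladium inserts into the C4a–I bond, 6-exo-dig syn-carbopalladation follows, and formate reduces the alkenylpalladium to the (E)-alkylidene F4. Hydrogenation (H2, Pd/C, EtOAc) from the ring face opposite the pseudoaxial C8 silyloxy group should give the cis compound 16; C5 is then under substrate control and any trans isomer is separated.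

2. Step 4. Ring closure of the hindered enaminone onto the ketone next to the silyloxy carbon may be slow, with competing O-cyclisation, and prolonged heating with amine and acid may enolise the α-silyloxy ketone and erode the configuration at C8.
Fallback, setting out from 6 and coming back at 9: neutral cyclodehydration of the triketone (PPh3, CCl4, THF, rt) gives the γ-pyrone F5, in which C8 is no longer α to a ketone. Ring transformation of the pyrone with 7 (EtOH, AcOH, 80 °C; amine addition, ring opening and reclosure) returns to 9.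

3. Step 3. Acylation of the dianion by the hindered α-silyloxy Weinreb amide may stall, or proton transfer from the amide to the dianion may compete with addition, returning starting materials.
Fallback, setting out from 3 and coming back at 6: reduction of 3 (i-Bu2AlH, THF, −78 °C) gives the α-silyloxy aldehyde F6. Aldol addition of dianion 5 at −78 °C gives the hydroxy diketone F7 (mixture at the carbinol carbon), and Dess–Martin oxidation returns to triketone 6.

**Further compounds**
F1 | step 10 | 6-[(1R)-1-[(tert-butyldimethylsilyl)oxy]-3-hydroxypropyl]-5-iodo-3-methoxy-1-(4-methoxybenzyl)-2-methylpyridin-4(1H)-one | COc1c(C)n(Cc2ccc(OC)cc2)c([C@H](O[Si](C)(C)C(C)(C)C)CCO)c(I)c1=O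
F2 | step 10 | 6-[(1R)-3-bromo-1-[(tert-butyldimethylsilyl)oxy]propyl]-5-iodo-3-methoxy-1-(4-methoxybenzyl)-2-methylpyridin-4(1H)-one | COc1c(C)n(Cc2ccc(OC)cc2)c([C@H](O[Si](C)(C)C(C)(C)C)CCBr)c(I)c1=O
F3 | step 10 | 6-[(1R)-1-[(tert-butyldimethylsilyl)oxy]-9-phenylnon-4-yn-1-yl]-5-iodo-3-methoxy-1-(4-methoxybenzyl)-2-methylpyridin-4(1H)-one | COc1c(C)n(Cc2ccc(OC)cc2)c([C@H](O[Si](C)(C)C(C)(C)C)CCC#CCCCCc2ccccc2)c(I)c1=O
F4 | step 10 | (8R,E)-8-[(tert-butyldimethylsilyl)oxy]-3-methoxy-1-(4-methoxybenzyl)-2-methyl-5-(5-phenylpentylidene)-5,6,7,8-tetrahydroquinolin-4(1H)-one | COc1c(C)n(Cc3ccc(OC)cc3)c2c(c1=O)/C(=C/CCCCc1ccccc1)CC[C@H]2O[Si](C)(C)C(C)(C)C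
F5 | step 4 | 2-[(1R)-1,3-bis[(tert-butyldimethylsilyl)oxy]propyl]-5-methoxy-6-methyl-4H-pyran-4-one | COc1c(C)oc([C@H](O[Si](C)(C)C(C)(C)C)CCO[Si](C)(C)C(C)(C)C)cc1=O
F6 | step 3 | (2R)-2,4-bis[(tert-butyldimethylsilyl)oxy]butanal | O=C[C@H](O[Si](C)(C)C(C)(C)C)CCO[Si](C)(C)C(C)(C)C
F7 | step 3 | (7R)-7,9-bis[(tert-butyldimethylsilyl)oxy]-6-hydroxy-3-methoxynonane-2,4-dione | CC(=O)C(OC)C(=O)CC(O)[C@H](O[Si](C)(C)C(C)(C)C)CCO[Si](C)(C)C(C)(C)C
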